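**What is counted.** Every unit of starting material charged stays in the count: free, in target, in self-condensation product, or bound in catalyst intermediate C. Call the free share a. Pairing alone is second order, so the reciprocal of a, less one, grows as k · c(starting material, charged) · t. The catalyst's draw only adds to that loss.

| flask | starting material | gas | free catalyst | temperature | remark | time |
|---|---|---|---|---|---|---|
| noon | 7.3 mM | 9 mM (held) | 15 mol% | 50 °C | run made earlier |  |
| spring | 39 mM | 9 mM (held) | 15 mol% | 72 °C | run made earlier |  |
| summer | 20 mM | 9 mM (held) | 13 mol% | 50 °C | run made earlier |  |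
| north-east | 20 mM | 9.0 mM (held) | 15 mol% | 70 °C |  | 30 min |
| east | 30 mM | 9.0 mM (held) | 15 mol% | 55 °C |  | 30 min |
| north | 6.0 mM | 9.0 mM (held) | 10 mol% | 70 °C |  | 30 min |
| west | 10 mM | 9.0 mM (held) | 15 mol% | 70 °C |  | 30 min |
| south-east | 6.0 mM | 9.0 mM (held) | 15 mol% | 90 °C |  | 30 min |

| run | time / min | target / % | starting material / % |
|---|---|---|---|
| noon | 10.0 | 0 | 90.3 |
| noon | 20.0 | 1.6 | 79.6 |
| noon | 25.0 | 3.0 | 74.6 |
| noon | 40.0 | 8.3 | 62.2 |
| noon | 50.0 | 11.3 | 55.5 |
| spring | 4.00 | 0.7 | 48.3 |
| spring | 8.00 | 3.9 | 29.2 |
| spring | 10.0 | 5.3 | 23.8 |
| spring | 15.0 | 9.6 | 13.9 |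
| spring | 20.0 | 13.9 | 8.3 |
| summer | 10.0 | 0 | 77.9 |
| summer | 20.0 | 2.1 | 60.5 |
| summer | 30.0 | 5.4 | 48.8 |
| summer | 40.0 | 8.5 | 39.2 |
| summer | 50.0 | 12.4 | 33.6 |

(scatter of a reading: 0.3 percentage points)
- percentages count the starting material that a species holds: one self-condensation product counts as two
- at the start none of coupling partner is dissolved
- steps that have been proposed: starting material + catalyst intermediate B -> catalyst intermediate C; 2 starting material -> self-condensation product; gas <-> coupling partner; catalyst intermediate A <-> by-product + catalyst intermediate B; coupling partner + free catalyst -> catalyst intermediate A; catalyst intermediate C <-> free catalyst + target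
- ranking by amount of target, in percent of the starting material charged, from high to low, at 30 min (north-east / east / north / west / south-east)
- the amount of target, in percent of the starting material charged of the flask you put first, at 30 min
- the amount of target, in percent of the starting material charged of the flask you put last, at 30 min

**Two ways.** I read k, the pair constant, from single readings. The first readings of the noon and summer runs, with target at 0% in both, give 0.00147 mM⁻¹ min⁻¹ and 0.00142 mM⁻¹ min⁻¹. Their charges of starting material are 7.3 mM and 20 mM, so this agreement is a real check on the second order, and I carry the noon figure forward for 50 °C. The spring run parts with itself: its first reading gives 0.00686 mM⁻¹ min⁻¹, its last 0.0142 mM⁻¹ min⁻¹, about twice as much. Between those readings target climbs from 0.7% to 13.9%, so the late figure cheats: it books the catalyst's draw as pairing. I keep the early one.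

**Powers of ten.** From the noon run at 50 °C to the spring run at 72 °C the constant climbs one power of ten per 32.9 K. For south-east, at 90 °C, my estimate from that is 0.0242 mM⁻¹ min⁻¹. The time in which pairing alone halves the free starting material, 1/(k c), I call the pairing half-life; in south-east it is 6.89 min. Pairing alone then leaves 18.7% free in south-east at 30 min. This sets a pace, not a target figure.

**The forecast.** It ranks south-east > west > north-east > north > east, with 27% on top (range 21% to 34%) and 10% last (range 8% to 12.5%). For south-east it says: “fast turnover, but starting material is exhausted”. My reckoning differs in that pairing by itself does not exhaust it by then.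

**The flasks.** The order comes out as south-east > west > north-east > north > east. South-east gives 48.4%, above the forecast's range, and east gives 11.6%, inside it.

    starting material + catalyst intermediate B → catalyst intermediate C (k = 0.932 M⁻¹ s⁻¹, Ea = 72.0 kJ mol⁻¹)
    2 starting material → self-condensation product (k = 0.0473 M⁻¹ s⁻¹, Ea = 68.0 kJ mol⁻¹)
    gas ⇌ coupling partner, rate k3*(csat - [coupling partner]) (kL = 0.00118 s⁻¹)
    catalyst intermediate A ⇌ by-product + catalyst intermediate B (K = 0.215 M, k = 0.0161 s⁻¹, Ea = 87.0 kJ mol⁻¹, ΔH = 9.00 kJ mol⁻¹)
    coupling partner + free catalyst → catalyst intermediate A (k = 1.97 M⁻¹ s⁻¹, Ea = 36.0 kJ mol⁻¹)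
    catalyst intermediate C ⇌ free catalyst + target (K = 0.00678 M, k = 0.0103 s⁻¹, Ea = 106 kJ mol⁻¹, ΔH = −30.0 kJ mol⁻¹)
    (constants at 70 °C)

**At rest?** South-east at 30 min is 4.35 pairing half-lives old. South-east's free starting material, the limiting reagent here, stands at 0.91%, less than pairing's 18.7%. Ten times the time adds 1.1 percentage points of target, so south-east has come to rest. East has a longer pairing half-life, 16.0 min, and is 1.88 of them old. East still holds 27% free and 5.95% bound in catalyst intermediate C, so east has not come to rest: by 300 min its target reaches 39.0%.

(The numbers in the tables are simulated with constants of no real substance; noise was put on by code.)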